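**Strategy.** The route rests on opening ring A between the gem-dimethyl carbon C4 and the ring-fusion methine C5 (drimane numbering), which unfolds the trans-decalin into an acyclic (E,E)-triene. The key step is a proton-initiated cation–olefin bicyclization: in one operation it forms C4–C5 and C9–C10, closes rings A and B and sets C5, C9 and C10. It exploits the trans ring fusion (H-5 anti to the C10 methyl) and the equatorial C1 oxygen beside C10, the only stereocenter of the precursor, which steers the chair–chair fold. The precursor is a farnesyl acetate analogue with an isopropenyl terminus that already carries the 4-methoxycinnamate at the future C1. Oxidation at C12 and C11 completes the dialdehyde.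

Key step: step 4

Remark on numbering: bicyclic compounds use drimane numbering (C1 bears the ester oxygen, C4 the two methyls, C5 and C10 are the ring-fusion carbons, C9 bears C11, C8 bears C12). In the acyclic chain, C8 becomes C1, C11 becomes C4, C6=C7 becomes C5=C10 and C2=C3 becomes C9=C8.

**Step 1**
Reactants: 1 geranyl acetate
Product: 3 (2E,6E)-3,7-dimethyl-8-oxoocta-2,6-dien-1-yl acetate, via allylic alcohol 2 (not isolated)
Conditions: SeO2 (cat.), tBuOOH, salicylic acid (cat.), CH2Cl2, rt; filtration; then MnO2, CH2Cl2, rt
Reagents that add atoms: selenium dioxide O=[Se]=O (delivers the oxygen atom); tert-butyl hydroperoxide CC(C)(C)OO (reoxidises selenium, net oxygen source)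
Why: SeO2/tBuOOH allylic oxidation (ene reaction, then 2,3-sigmatropic shift) selects the (E)-methyl group of the electron-richer terminal alkene, and MnO2 then takes the allylic alcohol to the (E)-enal without touching the acetate.

**Step 2**
Reactants: 3 (2E,6E)-3,7-dimethyl-8-oxoocta-2,6-dien-1-yl acetate; 4 4-bromo-2-methylbut-1-ene
Product: 7 (2E,6E,8R)-8-hydroxy-3,7,11-trimethyldodeca-2,6,11-trien-1-yl acetate, via Grignard reagent 5 (not isolated), via dialkylzinc 6 (not isolated)
Conditions: 4, Mg, Et2O; ZnCl2 (0.5 equiv), then 1,4-dioxane and filtration of the magnesium salts; then 3, Ti(OiPr)4, (1S,2S)-1,2-bis(trifluoromethanesulfonamido)cyclohexane (8 mol%), toluene, −20 °C; aq HCl work-up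
Reagents that add atoms: none
Why: Catalytic asymmetric addition of a dialkylzinc to an aldehyde under Ti(OiPr)4/bis-sulfonamide catalysis tolerates the acetate and suits α-branched enals, and the (1S,2S) ligand is chosen so that the alkyl group is delivered to the Re face of the formyl group, which sets the (8R) carbinol that becomes C1.

**Step 3**
Reactants: 7 (2E,6E,8R)-8-hydroxy-3,7,11-trimethyldodeca-2,6,11-trien-1-yl acetate; 8 (E)-3-(4-methoxyphenyl)prop-2-enoyl chloride
Product: 9 (2E,6E,8R)-1-acetoxy-3,7,11-trimethyldodeca-2,6,11-trien-8-yl (E)-3-(4-methoxyphenyl)prop-2-enoate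
Conditions: Et3N, 4-(dimethylamino)pyridine (cat.), CH2Cl2, 0 °C to rt
Reagents that add atoms: none
Why: Acylation of the secondary allylic alcohol under nucleophilic catalysis occurs at oxygen with retention at C8, so the ester is in place before any ring exists and never has to be introduced next to the quaternary C10.

**Step 4**
Reactants: 9 (2E,6E,8R)-1-acetoxy-3,7,11-trimethyldodeca-2,6,11-trien-8-yl (E)-3-(4-methoxyphenyl)prop-2-enoate
Product: 12 1β-[(E)-4-methoxycinnamoyloxy]drim-7-en-11-yl acetate (1R,5S,10S; H-5 α, H-9 α, CH3-10 β), via tertiary C4 carbocation 10 (not isolated), via bicyclic C8 carbocation 11 (not isolated)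
Conditions: FSO3H (5 equiv), 2-nitropropane, −78 °C, short reaction time; quench with Et3N in MeOH at −78 °C
Reagents that add atoms: none
Why: Markovnikov protonation of the isopropenyl group, the only alkene without an allylic acyloxy group, should give cation 10 at C4, which is attacked by C5 of the (E)-C5=C10 alkene while C9 of the (E)-C8=C9 alkene adds antiperiplanar to C10, and cation 11 then loses H-7 to give the C7=C8 alkene. The closest known reaction type is the superacid-induced biomimetic cation–olefin bicyclization of (E,E)-farnesyl acetate to drimenyl acetate. Ring A closes by 6-endo-trig attack on C5 (the C4–C5 bond) and ring B by 6-endo-trig attack of C9 on C10, both through chairs. C5, C9 and C10 are fixed relative to one another by the two (E)-alkenes (anti addition across C5=C10 gives the trans fusion, the (E)-C8=C9 geometry places CH2OAc equatorial) and relative to C1 by the chair in which the C1–O bond is pseudoequatorial, near the nodal plane of the C5=C10 π bond, while the axial C1–H bond hyperconjugates with the charge developing at C10; this fold gives the 1β ester cis to the C10 methyl. The step needs site-selective protonation, survival of the allylic ester and facial selectivity: the first follows from deactivation of both trisubstituted alkenes by their allylic esters, the second from the low temperature and from O-protonation of the cinnamate to a delocalised cation that is a poor leaving group and cannot act as a neighbouring group, and the third from the C1 stereocenter, the other fold giving a separable diastereomer and not the enantiomer.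

**Step 5**
Reactants: 12 1β-[(E)-4-methoxycinnamoyloxy]drim-7-en-11-yl acetate
Product: 13 12-hydroxy-1β-[(E)-4-methoxycinnamoyloxy]drim-7-en-11-yl acetate
Conditions: SeO2 (cat.), tBuOOH, CH2Cl2, rt
Reagents that add atoms: selenium dioxide O=[Se]=O (delivers the oxygen atom); tert-butyl hydroperoxide CC(C)(C)OO (reoxidises selenium, net oxygen source)
Why: SeO2 allylic oxidation of the trisubstituted C7=C8 alkene attacks the substituents on its more substituted carbon in the order CH3 before CH, so the C12 methyl is hydroxylated in preference to C9–H and C6, as in the known oxidation of drimenyl acetate, while the cinnamate alkene has no allylic hydrogen.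

**Step 6**
Reactants: 13 12-hydroxy-1β-[(E)-4-methoxycinnamoyloxy]drim-7-en-11-yl acetate
Product: 14 1β-[(E)-4-methoxycinnamoyloxy]drim-7-ene-11,12-diol
Conditions: K2CO3 (0.3 equiv), MeOH, 0 °C
Reagents that add atoms: none
Why: Base-catalysed transesterification (Zemplén-type methanolysis) should remove the unhindered primary acetate much faster than the conjugated secondary cinnamate that sits next to the quaternary C10.

**Step 7**
Reactants: 14 1β-[(E)-4-methoxycinnamoyloxy]drim-7-ene-11,12-diol
Product: 16 1β-[(E)-4-methoxycinnamoyloxy]drim-7-ene-11,12-dial (1R,5S,9R,10S; CNP0328580.1), via bis-alkoxysulfonium salt 15 (not isolated)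
Conditions: (COCl)2, DMSO, CH2Cl2, −78 °C; then Et3N, −78 to −20 °C; pH 7 buffer
Reagents that add atoms: none
Why: In the Swern oxidation both hydroxyls are converted to alkoxysulfonium ions before base is added, so no hydroxy aldehyde can close to a lactol, and the cold, brief exposure to Et3N limits epimerisation of the C9 formyl group, as in the oxidation of drim-7-ene-11,12-diol to polygodial.

**Compound list**
1 | geranyl acetate, (2E)-3,7-dimethylocta-2,6-dien-1-yl acetate | CC(=O)OC/C=C(\C)CCC=C(C)C | starting material
2 | (2E,6E)-8-hydroxy-3,7-dimethylocta-2,6-dien-1-yl acetate | CC(=O)OC/C=C(\C)CC/C=C(\C)CO | intermediate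
3 | (2E,6E)-3,7-dimethyl-8-oxoocta-2,6-dien-1-yl acetate | CC(=O)OC/C=C(\C)CC/C=C(\C)C=O | intermediate
4 | 4-bromo-2-methylbut-1-ene | C=C(C)CCBr | starting material
5 | (3-methylbut-3-en-1-yl)magnesium bromide | C=C(C)CC[Mg]Br | intermediate
6 | bis(3-methylbut-3-en-1-yl)zinc | C=C(C)CC[Zn]CCC(C)=C | intermediate
7 | (2E,6E,8R)-8-hydroxy-3,7,11-trimethyldodeca-2,6,11-trien-1-yl acetate | CC(=O)OC/C=C(\C)CC/C=C(\C)[C@H](O)CCC(C)=C | intermediate
8 | (E)-3-(4-methoxyphenyl)prop-2-enoyl chloride | COc1ccc(/C=C/C(=O)Cl)cc1 | starting material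
9 | (2E,6E,8R)-1-acetoxy-3,7,11-trimethyldodeca-2,6,11-trien-8-yl (E)-3-(4-methoxyphenyl)prop-2-enoate | COc1ccc(/C=C/C(=O)O[C@H](CCC(C)=C)/C(C)=C/CC/C(C)=C/COC(C)=O)cc1 | intermediate
10 | tertiary carbocation of 9 at chain C11 (future C4) | COc1ccc(/C=C/C(=O)O[C@H](CC[C+](C)C)/C(C)=C/CC/C(C)=C/COC(C)=O)cc1 | intermediate
11 | 1β-[(E)-4-methoxycinnamoyloxy]-11-acetoxydriman-8-yl cation (trans-fused) | COc1ccc(/C=C/C(=O)O[C@@H]2CCC(C)(C)[C@@H]3CC[C+](C)[C@H](COC(C)=O)[C@@]23C)cc1 | intermediate
12 | 1β-[(E)-4-methoxycinnamoyloxy]drim-7-en-11-yl acetate (H-5 α, H-9 α, CH3-10 β) | COc1ccc(/C=C/C(=O)O[C@@H]2CCC(C)(C)[C@@H]3CC=C(C)[C@H](COC(C)=O)[C@@]23C)cc1 | intermediate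
13 | 12-hydroxy-1β-[(E)-4-methoxycinnamoyloxy]drim-7-en-11-yl acetate | COc1ccc(/C=C/C(=O)O[C@@H]2CCC(C)(C)[C@@H]3CC=C(CO)[C@H](COC(C)=O)[C@@]23C)cc1 | intermediate
14 | 1β-[(E)-4-methoxycinnamoyloxy]drim-7-ene-11,12-diol | COc1ccc(/C=C/C(=O)O[C@@H]2CCC(C)(C)[C@@H]3CC=C(CO)[C@H](CO)[C@@]23C)cc1 | intermediate
15 | 11,12-bis(dimethylsulfonio-oxy) derivative of 14, dichloride | COc1ccc(/C=C/C(=O)O[C@@H]2CCC(C)(C)[C@@H]3CC=C(CO[S+](C)C)[C@H](CO[S+](C)C)[C@@]23C)cc1.[Cl-].[Cl-] | intermediate
16 | 1β-[(E)-4-methoxycinnamoyloxy]drim-7-ene-11,12-dial, (1R,5S,9R,10S) | COc1ccc(/C=C/C(=O)O[C@@H]2CCC(C)(C)[C@@H]3CC=C(C=O)[C@H](C=O)[C@@]23C)cc1 | target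

**Total step count:** 7. **Longest linear sequence:** 7 steps (1 to 16); the zinc reagent from 4 is made within step 2.

**Steps most likely to fail**

First, step 4. The O-protonated allylic cinnamate at C1 may ionise, the cascade may stall because the C5=C10 alkene beside the ester is too poor a nucleophile, or the fold may be unselective. The fallback sets out from 9 and activates the terminal alkene with a soft metal electrophile instead of a proton. Divalent mercury triflate as its N,N-dimethylaniline complex (Hg(OTf)2·PhNMe2, MeNO2, −20 °C, then aqueous NaCl) should give the bicyclic organomercurial chloride F1, in which one C4 methyl is CH2HgCl (C4 epimers are of no consequence). NaBH4 in aqueous NaOH/THF at 0 °C would then replace mercury by hydrogen and return to the route at 12. The ester stays unprotonated under these buffered conditions, at the cost of one more operation and stoichiometric mercury.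

Second, step 7. The C9 formyl group may epimerise under Et3N, or a mono-oxidised hydroxy aldehyde may close to a lactol that is oxidised on to the lactone. The fallback sets out from 13 and oxidises the two carbons one after the other, so that a free hydroxyl and a free aldehyde never coexist. MnO2 in CH2Cl2 should give the enal acetate F2. HC(OMe)3 with pyridinium p-toluenesulfonate in MeOH would protect it as the dimethyl acetal F3. K2CO3 in MeOH at 0 °C would free the C11 alcohol F4. Dess–Martin periodinane buffered with NaHCO3 would give the aldehyde acetal F5 without base-induced epimerisation. Aqueous oxalic acid in THF at 0 °C would unmask the enal and arrive at 16.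

Third, step 2. Enantiofacial control may be incomplete, or transfer of the homoallylic group from zinc may be sluggish. The fallback sets out from 3 and separates C–C bond formation from the stereochemical step. Grignard reagent 5 (1.05 equiv, THF, −78 °C) should add to the aldehyde in preference to the acetate and give the racemic alcohol F6. MnO2 in CH2Cl2 would give the dienone F7. Corey–Bakshi–Shibata reduction with (S)-1-methyl-3,3-diphenyltetrahydro-1H,3H-pyrrolo[1,2-c][1,3,2]oxazaborole (cat.) and catecholborane in toluene at −78 °C, with the alkenyl group as the large substituent, should return the (8R) alcohol 7.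

**Further compounds**
F1 | step 4 | 1β-[(E)-4-methoxycinnamoyloxy]-4-(chloromercuriomethyl)-18-nordrim-7-en-11-yl acetate, mixture of C4 epimers | COc1ccc(/C=C/C(=O)O[C@@H]2CCC(C)(C[Hg]Cl)[C@@H]3CC=C(C)[C@H](COC(C)=O)[C@@]23C)cc1
F2 | step 7 | 1β-[(E)-4-methoxycinnamoyloxy]-12-oxodrim-7-en-11-yl acetate | COc1ccc(/C=C/C(=O)O[C@@H]2CCC(C)(C)[C@@H]3CC=C(C=O)[C@H](COC(C)=O)[C@@]23C)cc1
F3 | step 7 | 12,12-dimethoxy-1β-[(E)-4-methoxycinnamoyloxy]drim-7-en-11-yl acetate | COc1ccc(/C=C/C(=O)O[C@@H]2CCC(C)(C)[C@@H]3CC=C(C(OC)OC)[C@H](COC(C)=O)[C@@]23C)cc1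
F4 | step 7 | 12,12-dimethoxy-1β-[(E)-4-methoxycinnamoyloxy]drim-7-en-11-ol | COc1ccc(/C=C/C(=O)O[C@@H]2CCC(C)(C)[C@@H]3CC=C(C(OC)OC)[C@H](CO)[C@@]23C)cc1
F5 | step 7 | 12,12-dimethoxy-1β-[(E)-4-methoxycinnamoyloxy]drim-7-en-11-al | COc1ccc(/C=C/C(=O)O[C@@H]2CCC(C)(C)[C@@H]3CC=C(C(OC)OC)[C@H](C=O)[C@@]23C)cc1
F6 | step 2 | (2E,6E)-8-hydroxy-3,7,11-trimethyldodeca-2,6,11-trien-1-yl acetate, racemic at C8 | CC(=O)OC/C=C(\C)CC/C=C(\C)C(O)CCC(C)=C
F7 | step 2 | (2E,6E)-3,7,11-trimethyl-8-oxododeca-2,6,11-trien-1-yl acetate | CC(=O)OC/C=C(\C)CC/C=C(\C)C(=O)CCC(C)=C
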